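No rate constant comes with these flasks, so the one that matters has to be read from the two earlier runs.

| flask | starting material | coupling partner | second substrate | third substrate | remark | time |
|---|---|---|---|---|---|---|
| south-west | 30 mM | 38 mM (in portions, 4) | 60 mM | 6 mM | run made earlier; portions every 25 min |  |
| north-west | 30 mM | 59 mM (in portions, 4) | 60 mM | 6 mM | run made earlier; portions every 25 min |  |
| grey | 30 mM | 27.0 mM (in portions, 4) | 60.0 mM | 6.00 mM | the portions of coupling partner follow each other after 25 min, the first at the start | 8.0 h |
| amber | 30 mM | 27.0 mM (in portions, 4) | 60.0 mM | 6.00 mM | the portions of coupling partner follow each other after 25 min, the first at the start | 5.0 h |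
| green | 30 mM | 27.0 mM (in portions, 4) | 60.0 mM | 6.00 mM | the portions of coupling partner follow each other after 25 min, the first at the start | 6.0 h |

| run | time / h | starting material / % | side product / % | target / % |
|---|---|---|---|---|
| south-west | 0.500 | 95.0 | 0.8 | 4.0 |
| south-west | 1.50 | 82.2 | 1.9 | 16.6 |
| south-west | 3.00 | 72.4 | 5.2 | 22.5 |
| south-west | 4.00 | 69.0 | 7.3 | 22.6 |
| south-west | 6.00 | 65.0 | 12.6 | 22.4 |
| north-west | 1.33 | 76.5 | 1.9 | 21.3 |
| north-west | 2.50 | 60.6 | 6.1 | 33.5 |
| north-west | 4.00 | 52.6 | 9.8 | 36.9 |
| north-west | 5.00 | 49.1 | 14.0 | 36.0 |
| north-west | 6.00 | 46.7 | 16.9 | 36.4 |

(readings scatter by 0.5 percentage points)

- which of these there is most of at the end, counted by the starting material in it, grey (starting material / side product / target)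
- which of these there is most of at the end, counted by the starting material in it, amber (starting material / side product / target)
- which of these there is most of at the end, counted by the starting material in it, green (starting material / side product / target)
- amount of the one of these that there is most of at the end, in percent of the starting material charged, grey
- amount of the one of these that there is most of at the end, in percent of the starting material charged, amber
- amount of the one of these that there is most of at the end, in percent of the starting material charged, green

- percentages count the starting material that a species holds: one side product counts as two
- a reading or a percentage of target counts all its forms, free or not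

In the south-west run, starting material falls by 0.145 /h of what is present between 0.500 h and 1.50 h, by 0.0846 /h up to 3.00 h, and by 0.0359 /h up to 6.00 h. The rate therefore slows by a factor of 1.71, then 2.36. Over the last stretch target reads flat, with a mean of 22.4%. Dividing that rate by the mean target fraction gives 0.160 /h. The north-west run, with a mean target of 36.6%, gives 0.162 /h, close to the south-west value. Their mean, 0.161 /h, is the drain constant: the fractional rate of loss of starting material per unit fraction of the charge held as target. It is read from the whole fall of starting material, so any starting material still turning into target over that stretch is counted in it.

Grey, amber and green share one recipe and differ in time. My own reckoning takes the plateau target per mM of partner, 0.177 and 0.186, which puts the new plateau at 16.4%. The south-west loss by 3.00 h, scaled to the new charge, leaves 80.4%. Replacing the target curve by this mean gives a drain of 0.0264 /h, slower than the south-west 0.0359 /h. Starting material then stands at 76.3% in amber, 74.3% in green and 70.5% in grey. The gap between the two yields moves the grey figure by 0.47 percentage points, while starting material stays far above the plateau, so the choice of largest holder is safe.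

The forecast also names starting material in each flask, with 77% (74% to 80%) for amber, 75% (71.5% to 78%) for green and 71.5% (67.5% to 75%) for grey, each above my figure. Of the drain it says: “This rises with target even though starting material is lower”.

Starting material ends largest in amber at 77.1%, green at 75.5% and grey at 72.9%.

    starting material + coupling partner → target (k = 14.0 /M/h)
    starting material + target → side product (k = 2.90 /M/h)
    third substrate + target ⇌ idle adduct, settled at all times (K = 130 /M)
    third substrate + coupling partner → third product (k = 130 /M/h)
    coupling partner ⇌ dormant form (K = 1.60, k = 0.600 /h)
    second substrate + coupling partner → second product (k = 16.0 /M/h)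

Target stands lower in grey, 14.3%, than in amber, 15.4%, with 1.3% of the partner free in grey. The drain constant, applied to these two target values from amber's end to grey's, gives 71.7%. The neighbour with 11 mM of partner ends at 8.0 h with 90.0% starting material and 5.32% target. Its drain from 3.00 h reckons to 3.9 points, and its side product stands at 4.70%.

The runs come from a simulation with constants of no real substance, and the scatter is random.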